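**Remark on the chemistry (assumptions).** Bicyclic compounds are named with labdane numbering: C1–C10 ring carbons, C11–C16 side chain, C17 on C8, C18 the oxygenated carbon on C4, C19 the methyl on C4, C20 on C10. The target is (4S,5S,8S,9S,10R,13S) with a (Z)-2-methylbut-2-enoate (angelate) on O18. (R)-3-Methylglutaric acid monomethyl ester is taken as a purchasable chiral building block.

## Retrosynthetic overview

1. Endgame: angelate on O18 and tert-butyl ester cleavage last. C8–OH and C9–H are set together by syn-hydroboration of a C8=C9 alkene from the face opposite the axial C10 methyl.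
2. The C8=C9 alkene comes from a 6-oxo-8-ene (dienyl triflate, formate reduction, hydrogenation); the C6 carbonyl is a temporary activating group.
3. Key disconnection of C5–C10 and C7–C8 leads to acyclic keto-enone 18. The enabling feature: in ring B, C6 sits between C5 and C7 (a C6 ketone makes them a 1,3-dinucleophile) and C9 sits between C8 and C10 (carbinol C8 and quaternary C10 are the carbonyl and β-carbon of a methyl enone); C1–C3 of ring A tether the two units.
4. 18 arises by Negishi union of a C1–C7 iodide (C4 set by palladium-catalysed decarboxylative asymmetric allylic alkylation) with a vinyl triflate made from acetylacetone and a glutarate-derived iodide (C13 bought).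
5. Ring order: ring A (Michael addition) then ring B (aldol condensation), both in step 14.

Key step: step 14

## Route

Step 1
Reactants: 1 δ-valerolactone; 2 allyl chloroformate
Product: 3 allyl 2-oxotetrahydro-2H-pyran-3-carboxylate (racemic)
Conditions: LiN(i-Pr)2 (2.1 equiv), THF, −78 °C; then 2, −78 → −30 °C; aq. NH4Cl
Reagents that add atoms: none
Why: Claisen-type C-acylation of the lactone lithium enolate by the chloroformate, the second equivalent of base holding the more acidic product as its enolate; the new centre is enolisable and of no consequence.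

Step 2
Reactants: 3 allyl 2-oxotetrahydro-2H-pyran-3-carboxylate
Product: 4 allyl 3-methyl-2-oxotetrahydro-2H-pyran-3-carboxylate (racemic)
Conditions: MeI, K2CO3, acetone, 45 °C
Reagents that add atoms: methyl iodide, CI
Why: Alkylation of the stabilised 1,3-dicarbonyl enolate gives the racemic quaternary ester, the substrate needed for a stereoablative allylation.

Step 3
Reactants: 4 allyl 3-methyl-2-oxotetrahydro-2H-pyran-3-carboxylate
Product: 5 (S)-3-allyl-3-methyltetrahydro-2H-pyran-2-one
Conditions: Pd2(dba)3 (2.5 mol %), (S)-(CF3)3-t-BuPHOX (6 mol %), toluene, 40 °C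
Reagents that add atoms: none
Why: Palladium-catalysed decarboxylative asymmetric allylic alkylation (Tsuji–Trost type): zerovalent palladium ionises the allyl ester, CO2 is lost and the PHOX ligand controls the face of C-allylation of the prochiral enolate, so C4 is set by catalyst control, the (S)-ligand being chosen by analogy with the ketone and lactam series.

Step 4
Reactants: 5 (S)-3-allyl-3-methyltetrahydro-2H-pyran-2-one
Product: 6 (S)-2-allyl-2-methylpentane-1,5-diol
Conditions: LiAlH4, THF, 0 °C → rt; Fieser work-up
Reagents that add atoms: none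
Why: Hydride reduction of the lactone to the 1,5-diol leaves the quaternary centre and the alkene untouched.

Step 5
Reactants: 6 (S)-2-allyl-2-methylpentane-1,5-diol
Product: 7 (S)-2-(3-iodopropyl)-2-methylpent-4-en-1-ol
Conditions: I2, PPh3, imidazole (2.2 equiv each), CH2Cl2, 0 °C → rt; aq. Na2S2O3
Reagents that add atoms: iodine, II
Why: Appel iodination: the neopentyl alkoxyphosphonium ion at O18 cannot undergo SN2 displacement and returns the alcohol on work-up, so only the unhindered C1 alcohol becomes the iodide.

Step 6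
Reactants: 7 (S)-2-(3-iodopropyl)-2-methylpent-4-en-1-ol
Product: 8 (S)-4-(benzyloxymethyl)-7-iodo-4-methylhept-1-ene
Conditions: BnOC(=NH)CCl3, TfOH (5 mol %), CH2Cl2/cyclohexane, 0 °C → rt
Reagents that add atoms: benzyl 2,2,2-trichloroacetimidate, ClC(Cl)(Cl)C(=N)OCc1ccccc1
Why: Acid-catalysed trichloroacetimidate benzylation avoids an alkoxide, which would displace the iodide intramolecularly to a tetrahydropyran.

Step 7
Reactants: 9 (R)-5-methoxy-3-methyl-5-oxopentanoic acid
Product: 10 1-tert-butyl 5-methyl (S)-3-methylpentanedioate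
Conditions: Boc2O, DMAP (cat.), t-BuOH, 30 °C
Reagents that add atoms: di-tert-butyl dicarbonate, CC(C)(C)OC(=O)OC(=O)OC(C)(C)C
Why: Esterification of the free acid through its mixed carbonic anhydride leaves the methyl ester and the bought C13 centre untouched (the descriptor changes only by priority).

Step 8
Reactants: 10 1-tert-butyl 5-methyl (S)-3-methylpentanedioate
Product: 11 tert-butyl (S)-5-hydroxy-3-methylpentanoate
Conditions: LiBH4, THF, MeOH (1 equiv), 0 °C → rt
Reagents that add atoms: none
Why: Chemoselective borohydride reduction of the methyl ester, the hindered tert-butyl ester reacting far more slowly.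

Step 9
Reactants: 11 tert-butyl (S)-5-hydroxy-3-methylpentanoate
Product: 12 tert-butyl (R)-5-iodo-3-methylpentanoate
Conditions: I2, PPh3, imidazole, CH2Cl2, 0 °C
Reagents that add atoms: iodine, II
Why: Appel iodination of the primary alcohol (descriptor change by priority only).

Step 10
Reactants: 12 tert-butyl (R)-5-iodo-3-methylpentanoate; 13 pentane-2,4-dione
Product: 14 tert-butyl (S)-6-acetyl-3-methyl-7-oxooctanoate
Conditions: K2CO3, acetone, reflux
Reagents that add atoms: none
Why: C-alkylation of the soft acetylacetone enolate by the primary iodide under mild carbonate conditions installs C11–C15 on the future C9.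

Step 11
Reactants: 14 tert-butyl (S)-6-acetyl-3-methyl-7-oxooctanoate
Product: 15 tert-butyl (3S,6Z)-6-acetyl-3-methyl-7-(trifluoromethylsulfonyloxy)oct-6-enoate
Conditions: NaH, THF, 0 °C; PhNTf2, 0 °C → rt
Reagents that add atoms: N-phenylbis(trifluoromethanesulfonimide), O=S(=O)(N(c1ccccc1)S(=O)(=O)C(F)(F)F)C(F)(F)F
Why: O-triflation of the chelated sodium enolate of a symmetric diketone gives one constitutional isomer, expected Z from the chelate (the geometry is of no later consequence).

Step 12
Reactants: 8 (S)-4-(benzyloxymethyl)-7-iodo-4-methylhept-1-ene; 15 tert-butyl (3S,6Z)-6-acetyl-3-methyl-7-(trifluoromethylsulfonyloxy)oct-6-enoate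
Product: 17 tert-butyl (3S,6Z,11S)-6-acetyl-11-(benzyloxymethyl)-3,7,11-trimethyltetradeca-6,13-dienoate, via alkylzinc iodide 16 (not isolated)
Conditions: Zn dust (activated with Me3SiCl/BrCH2CH2Br), LiCl, THF, 40 °C; then 15, Pd(dppf)Cl2 (5 mol %), THF, 50 °C
Reagents that add atoms: none
Why: Zinc insertion into the primary C–I bond followed by Negishi sp3–sp2 cross-coupling with the vinyl triflate forms C1–C10, the organozinc tolerating ketone, ester, benzyl ether and terminal alkene.

Step 13
Reactants: 17 tert-butyl (3S,6Z,11S)-6-acetyl-11-(benzyloxymethyl)-3,7,11-trimethyltetradeca-6,13-dienoate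
Product: 18 tert-butyl (3S,6Z,11S)-6-acetyl-11-(benzyloxymethyl)-3,7,11-trimethyl-13-oxotetradec-6-enoate
Conditions: PdCl2 (10 mol %), CuCl (30 mol %), O2 (1 atm), DMF/H2O 7:1, rt
Reagents that add atoms: water, O (source of the ketone oxygen; dioxygen, O=O, is the terminal oxidant)
Why: Tsuji–Wacker oxidation converts the monosubstituted terminal alkene into the C6 methyl ketone (Markovnikov), the tetrasubstituted enone alkene being inert.

Step 14
Reactants: 18 tert-butyl (3S,6Z,11S)-6-acetyl-11-(benzyloxymethyl)-3,7,11-trimethyl-13-oxotetradec-6-enoate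
Product: 21 tert-butyl (4S,5S,10R,13S)-18-(benzyloxy)-6-oxolabd-8-en-15-oate, via Michael adduct 19 (not isolated), via potassium dienolate 20 (not isolated)
Conditions: KOt-Bu (3 equiv), t-BuOH/THF, 25 → 50 °C; then cold 10% aq. AcOH
Reagents that add atoms: none
Why: tert-Butoxide equilibrates the ketone enolates of 18, and only the C5 enolate of the C6 methyl ketone can reach the enone β-carbon C10 through a six-membered chair (6-exo-trig intramolecular Michael addition closing ring A; the C7 enolate would need an eight-membered ring), giving diketone 19. Ring B then closes by 6-(enolendo)-exo-trig aldol addition of C7 to the C8 ketone and E1cB loss of water, which pulls the reversible, sterically demanding Michael step forward; the closest known reaction type is the Robinson annulation (tandem Michael addition/aldol condensation), run here with both bonds intramolecular, and the aldol should go this way round because the alternative (C17 onto C6) attacks a carbonyl flanked by the quaternary C4 and C10. C10 is set relative to the C4 centre in the chair: the branched C9 carbon takes the equatorial site so the C10 methyl is axial, and the smaller C4 methyl rather than CH2OBn should occupy the 1,3-diaxial position facing it (the cis C19/C20 relation of the target); this relay is expected to be modest and the minor C4/C10 diastereomer would be removed by chromatography of 21. C5 stays epimerisable next to the C6 carbonyl and should settle as the trans ring fusion (H5 anti to the C10 methyl). With excess base the bicyclic enone rests as the linear C6–C9 dienolate 20, which deliberately erases the uncontrolled C9 centre, and kinetic protonation at C7 by acetic acid delivers the β,γ-unsaturated ketone 21. The selectivities needed are therefore C5 over C7 attack in the Michael step (ring size), C8 over C6 as aldol acceptor (hindrance) and face selection at C10 (relay from C4).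

Step 15
Reactants: 21 tert-butyl (4S,5S,10R,13S)-18-(benzyloxy)-6-oxolabd-8-en-15-oate
Product: 22 tert-butyl (4S,5S,10R,13S)-18-(benzyloxy)-6-(trifluoromethylsulfonyloxy)labda-6,8-dien-15-oate
Conditions: KN(SiMe3)2, THF, −78 °C; PhNTf2, −78 → 0 °C
Reagents that add atoms: N-phenylbis(trifluoromethanesulfonimide), O=S(=O)(N(c1ccccc1)S(=O)(=O)C(F)(F)F)C(F)(F)F
Why: Deprotonation of the doubly activated C7 methylene (α to the ketone and allylic) regenerates the linear dienolate, which is O-triflated (enol triflate formation).

Step 16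
Reactants: 22 tert-butyl (4S,5S,10R,13S)-18-(benzyloxy)-6-(trifluoromethylsulfonyloxy)labda-6,8-dien-15-oate
Product: 23 tert-butyl (4S,5S,10R,13S)-18-(benzyloxy)labda-6,8-dien-15-oate
Conditions: Pd(OAc)2 (5 mol %), PPh3 (10 mol %), HCO2H, Et3N, DMF, 60 °C
Reagents that add atoms: none
Why: Palladium-catalysed formate reduction of the dienyl triflate (oxidative addition, formate exchange, decarboxylation, C–H reductive elimination) removes the temporary C6 oxygen.

Step 17
Reactants: 23 tert-butyl (4S,5S,10R,13S)-18-(benzyloxy)labda-6,8-dien-15-oate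
Product: 24 tert-butyl (4S,5S,10R,13S)-18-hydroxylabd-8-en-15-oate
Conditions: H2 (1 atm), Pd/C (10 wt % Pd), EtOAc, rt
Reagents that add atoms: none
Why: Heterogeneous hydrogenation should saturate only the accessible cis-disubstituted C6=C7 bond and hydrogenolyse the benzyl ether, the tetrasubstituted C8=C9 alkene resisting reduction and being the sink of any palladium-hydride isomerisation.

Step 18
Reactants: 24 tert-butyl (4S,5S,10R,13S)-18-hydroxylabd-8-en-15-oate
Product: 25 tert-butyl (4S,5S,8S,9S,10R,13S)-8,18-dihydroxylabdan-15-oate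
Conditions: BH3·THF (4 equiv), THF, 0 → 40 °C; then NaOH, H2O2, 0 °C → rt
Reagents that add atoms: hydrogen peroxide, OO
Why: Brown hydroboration–oxidation: syn addition of H–B to the face opposite the axial C10 methyl, boron going to the less hindered C8 (C9 is flanked by quaternary C10), and oxidation with retention should give the equatorial 8-OH and axial 9-H, so C8 and C9 are set in one event by substrate control.

Step 19
Reactants: 25 tert-butyl (4S,5S,8S,9S,10R,13S)-8,18-dihydroxylabdan-15-oate; 26 angelic acid
Product: 28 tert-butyl (4S,5S,8S,9S,10R,13S)-8-hydroxy-18-[(Z)-2-methylbut-2-enoyloxy]labdan-15-oate, via mixed anhydride 27 (not isolated)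
Conditions: 26, 2,4,6-trichlorobenzoyl chloride, Et3N, toluene, rt; then 25, 80 °C
Reagents that add atoms: none
Why: Yamaguchi-type esterification through the mixed anhydride without a nucleophilic amine catalyst should avoid Z to E isomerisation of the angelate, and only the primary O18 is acylated because the tertiary C8–OH is too hindered.

Step 20
Reactants: 28 tert-butyl (4S,5S,8S,9S,10R,13S)-8-hydroxy-18-[(Z)-2-methylbut-2-enoyloxy]labdan-15-oate
Product: 30 (4S,5S,8S,9S,10R,13S)-8-hydroxy-18-[(Z)-2-methylbut-2-enoyloxy]labdan-15-oic acid, via bis-silyl intermediate 29 (not isolated)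
Conditions: Me3SiOTf, 2,6-lutidine, CH2Cl2, 0 °C; then 5% aq. citric acid, THF
Reagents that add atoms: none
Why: Silyl triflate-mediated tert-butyl ester cleavage under buffered aprotic conditions expels isobutene and masks the tertiary alcohol as its silyl ether, so no cation forms at C8, and mild aqueous acid removes both silyl groups without touching the angelate.

## Compound list

1 | δ-valerolactone | O=C1CCCCO1 | starting material
2 | allyl chloroformate | C=CCOC(=O)Cl | starting material
3 | allyl 2-oxotetrahydro-2H-pyran-3-carboxylate (racemic) | C=CCOC(=O)C1CCCOC1=O | intermediate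
4 | allyl 3-methyl-2-oxotetrahydro-2H-pyran-3-carboxylate (racemic) | C=CCOC(=O)C1(C)CCCOC1=O | intermediate
5 | (S)-3-allyl-3-methyltetrahydro-2H-pyran-2-one | C=CC[C@]1(C)CCCOC1=O | intermediate
6 | (S)-2-allyl-2-methylpentane-1,5-diol | OC[C@](C)(CC=C)CCCO | intermediate
7 | (S)-2-(3-iodopropyl)-2-methylpent-4-en-1-ol | OC[C@](C)(CC=C)CCCI | intermediate
8 | (S)-4-(benzyloxymethyl)-7-iodo-4-methylhept-1-ene | c1ccccc1COC[C@](C)(CC=C)CCCI | intermediate
9 | (R)-5-methoxy-3-methyl-5-oxopentanoic acid | COC(=O)C[C@H](C)CC(=O)O | starting material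
10 | 1-tert-butyl 5-methyl (S)-3-methylpentanedioate | COC(=O)C[C@H](C)CC(=O)OC(C)(C)C | intermediate
11 | tert-butyl (S)-5-hydroxy-3-methylpentanoate | OCC[C@H](C)CC(=O)OC(C)(C)C | intermediate
12 | tert-butyl (R)-5-iodo-3-methylpentanoate | ICC[C@H](C)CC(=O)OC(C)(C)C | intermediate
13 | pentane-2,4-dione | CC(=O)CC(C)=O | starting material
14 | tert-butyl (S)-6-acetyl-3-methyl-7-oxooctanoate | CC(=O)C(C(C)=O)CC[C@H](C)CC(=O)OC(C)(C)C | intermediate
15 | tert-butyl (3S,6Z)-6-acetyl-3-methyl-7-(trifluoromethylsulfonyloxy)oct-6-enoate | C/C(OS(=O)(=O)C(F)(F)F)=C(\CC[C@H](C)CC(=O)OC(C)(C)C)C(C)=O | intermediate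
16 | [(4S)-4-(benzyloxymethyl)-4-methylhept-6-en-1-yl]zinc iodide | c1ccccc1COC[C@](C)(CC=C)CCC[Zn]I | intermediate
17 | tert-butyl (3S,6Z,11S)-6-acetyl-11-(benzyloxymethyl)-3,7,11-trimethyltetradeca-6,13-dienoate | c1ccccc1COC[C@](C)(CC=C)CCC/C(C)=C(/CC[C@H](C)CC(=O)OC(C)(C)C)C(C)=O | intermediate
18 | tert-butyl (3S,6Z,11S)-6-acetyl-11-(benzyloxymethyl)-3,7,11-trimethyl-13-oxotetradec-6-enoate | c1ccccc1COC[C@](C)(CC(C)=O)CCC/C(C)=C(/CC[C@H](C)CC(=O)OC(C)(C)C)C(C)=O | intermediate
19 | tert-butyl (3S)-6-[(1S,2S,3S)-2-acetyl-3-(benzyloxymethyl)-1,3-dimethylcyclohexyl]-3-methyl-7-oxooctanoate (C6 of the octanoate equilibrating, not defined) | c1ccccc1COC[C@@]1(C)CCC[C@@](C)(C(CC[C@H](C)CC(=O)OC(C)(C)C)C(C)=O)[C@@H]1C(C)=O | intermediate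
20 | potassium (4S,5S,10R,13S)-18-(benzyloxy)-15-tert-butoxy-15-oxolabda-6,8-dien-6-olate | c1ccccc1COC[C@@]1(C)CCC[C@]2(C)[C@@H]1C([O-])=CC(C)=C2CC[C@H](C)CC(=O)OC(C)(C)C.[K+] | intermediate
21 | tert-butyl (4S,5S,10R,13S)-18-(benzyloxy)-6-oxolabd-8-en-15-oate | c1ccccc1COC[C@@]1(C)CCC[C@]2(C)[C@@H]1C(=O)CC(C)=C2CC[C@H](C)CC(=O)OC(C)(C)C | intermediate
22 | tert-butyl (4S,5S,10R,13S)-18-(benzyloxy)-6-(trifluoromethylsulfonyloxy)labda-6,8-dien-15-oate | c1ccccc1COC[C@@]1(C)CCC[C@]2(C)[C@@H]1C(OS(=O)(=O)C(F)(F)F)=CC(C)=C2CC[C@H](C)CC(=O)OC(C)(C)C | intermediate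
23 | tert-butyl (4S,5S,10R,13S)-18-(benzyloxy)labda-6,8-dien-15-oate | c1ccccc1COC[C@@]1(C)CCC[C@]2(C)[C@@H]1C=CC(C)=C2CC[C@H](C)CC(=O)OC(C)(C)C | intermediate
24 | tert-butyl (4S,5S,10R,13S)-18-hydroxylabd-8-en-15-oate | OC[C@@]1(C)CCC[C@]2(C)[C@@H]1CCC(C)=C2CC[C@H](C)CC(=O)OC(C)(C)C | intermediate
25 | tert-butyl (4S,5S,8S,9S,10R,13S)-8,18-dihydroxylabdan-15-oate | OC[C@@]1(C)CCC[C@]2(C)[C@@H]1CC[C@](C)(O)[C@H]2CC[C@H](C)CC(=O)OC(C)(C)C | intermediate
26 | angelic acid, (Z)-2-methylbut-2-enoic acid | C/C=C(/C)C(=O)O | starting material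
27 | (Z)-2-methylbut-2-enoic 2,4,6-trichlorobenzoic anhydride | C/C=C(/C)C(=O)OC(=O)c1c(Cl)cc(Cl)cc1Cl | intermediate
28 | tert-butyl (4S,5S,8S,9S,10R,13S)-8-hydroxy-18-[(Z)-2-methylbut-2-enoyloxy]labdan-15-oate | C/C=C(/C)C(=O)OC[C@@]1(C)CCC[C@]2(C)[C@@H]1CC[C@](C)(O)[C@H]2CC[C@H](C)CC(=O)OC(C)(C)C | intermediate
29 | trimethylsilyl (4S,5S,8S,9S,10R,13S)-18-[(Z)-2-methylbut-2-enoyloxy]-8-(trimethylsilyloxy)labdan-15-oate | C/C=C(/C)C(=O)OC[C@@]1(C)CCC[C@]2(C)[C@@H]1CC[C@](C)(O[Si](C)(C)C)[C@H]2CC[C@H](C)CC(=O)O[Si](C)(C)C | intermediate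
30 | (4S,5S,8S,9S,10R,13S)-8-hydroxy-18-[(Z)-2-methylbut-2-enoyloxy]labdan-15-oic acid (CNP0315745.1) | C/C=C(/C)C(=O)OC[C@@]1(C)CCC[C@]2(C)[C@@H]1CC[C@](C)(O)[C@H]2CC[C@H](C)CC(=O)O | target

## Step count and risks

Total step count: 20. Longest linear sequence: 15 steps (steps 1–6 and 12–20, from δ-valerolactone); steps 7–11 form the five-step side branch.

**Steps most likely to fail**

Step 14 (key step). The C–C bond between the neopentyl-type C5 enolate and the tetrasubstituted enone carbon may form more slowly than γ-deprotonation of the enone and vinylogous aldol closure of C1 onto the C6 ketone. The discrimination between methyl and benzyloxymethyl at C4 may also be weak. Fallback, from 18 back to 21, with the two bonds made in separate operations and the hindered bond under enamine rather than enolate activation: pyrrolidine and acetic acid in toluene at 60 °C, then aqueous hydrolysis, should give the Stork enamine Michael product, the monocyclic diketone 19, now isolated. p-Toluenesulfonic acid in refluxing toluene with water removal would then close ring B to the conjugated 7-en-6-one F1 (mixture at C9). Treatment of F1 with KOt-Bu in t-BuOH followed by a cold acetic acid quench deconjugates it to 21.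

Step 18. Hydroboration of the hindered tetrasubstituted alkene may be slow, or boron may be delivered to C9. Fallback, from 21 back to 25, in which the C6 carbonyl delivers the oxygen to C8 and is then excised: mild acid (oxalic acid, ethanol) reconjugates 21 with kinetic protonation at C9 on the face opposite the C10 methyl to give the 7-en-6-one with natural C9 configuration F2. Weitz–Scheffer epoxidation (H2O2, NaOH, methanol, 0 °C), expected anti to the C10 methyl, gives the epoxy ketone F3. Wharton transposition (N2H4·H2O, catalytic acetic acid, methanol) gives the 6-en-8-ol F4. Hydrogenation over Pd/C saturates the alkene, removes the benzyl group and arrives at 25. This fallback carries its own uncertainty at C9 and in the epoxidation face.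

Step 17. Hydrogenation of the conjugated diene may over-reduce or stop at the 7-ene by 1,4-addition. Fallback, from 23 back to 25, with a chemoselective non-catalytic reduction and the debenzylation moved to the end: diimide generated from 2-nitrobenzenesulfonyl hydrazide and Et3N reduces only the disubstituted alkene to give the benzyl-protected 8-ene F5. Hydroboration–oxidation as in step 18 gives the benzyl ether tertiary alcohol F6. Hydrogenolysis over Pd/C, now with no alkene present, gives 25.

## Further compounds

F1 | step 14 | tert-butyl (4S,5S,10S,13S)-18-(benzyloxy)-6-oxolabd-7-en-15-oate (C9 not defined) | c1ccccc1COC[C@@]1(C)CCC[C@]2(C)[C@@H]1C(=O)C=C(C)C2CC[C@H](C)CC(=O)OC(C)(C)C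
F2 | step 18 | tert-butyl (4S,5S,9R,10S,13S)-18-(benzyloxy)-6-oxolabd-7-en-15-oate | c1ccccc1COC[C@@]1(C)CCC[C@]2(C)[C@@H]1C(=O)C=C(C)[C@H]2CC[C@H](C)CC(=O)OC(C)(C)C
F3 | step 18 | tert-butyl (4S,5S,7R,8R,9S,10S,13S)-18-(benzyloxy)-7,8-epoxy-6-oxolabdan-15-oate | c1ccccc1COC[C@@]1(C)CCC[C@]2(C)[C@@H]1C(=O)[C@@H]3O[C@]3(C)[C@H]2CC[C@H](C)CC(=O)OC(C)(C)C
F4 | step 18 | tert-butyl (4S,5S,8S,9S,10R,13S)-18-(benzyloxy)-8-hydroxylabd-6-en-15-oate | c1ccccc1COC[C@@]1(C)CCC[C@]2(C)[C@@H]1C=C[C@](C)(O)[C@H]2CC[C@H](C)CC(=O)OC(C)(C)C
F5 | step 17 | tert-butyl (4S,5S,10R,13S)-18-(benzyloxy)labd-8-en-15-oate | c1ccccc1COC[C@@]1(C)CCC[C@]2(C)[C@@H]1CCC(C)=C2CC[C@H](C)CC(=O)OC(C)(C)C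
F6 | step 17 | tert-butyl (4S,5S,8S,9S,10R,13S)-18-(benzyloxy)-8-hydroxylabdan-15-oate | c1ccccc1COC[C@@]1(C)CCC[C@]2(C)[C@@H]1CC[C@](C)(O)[C@H]2CC[C@H](C)CC(=O)OC(C)(C)C
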